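Locants follow the numbering in the first section. They coincide with spiro[5.5]undecane numbering and are not always the lowest IUPAC locants.

## Analysis of the target

1. The target is a spiro[5.5]undecane. Ring A holds C1 (C(OH)CH3), C2, C3 (CHBr), C4 and C5 (CMe2); C6 is the spiro atom; ring B holds C7=C8, C9, C10 and C11; C12 is the exocyclic =CHBr carbon on C9.
2. In ring A three contiguous carbons (C1, C6, C5) are fully substituted. In ring B the C7=C8 bond is conjugated with the (E)-C9=C12 bond, with Br trans to C8 and cis to C10.
3. The stereocentres are 1S, 3R and 6S. The C1 hydroxyl lies on the ring-A face that carries C11; the C1 methyl and the C3 bromine lie on the face that carries C7. OH and Br are therefore 1,3-trans, and in the favoured chair the OH is axial (syn to one C5 methyl), the bromine equatorial and C7 axial.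
4. C6 is stereogenic only because one ring-B arm starts with an sp2 carbon (C7) and the other with an sp3 carbon (C11). Its configuration must therefore be created in a C–C bond formation directly beside the CMe2 group.
5. The tertiary alcohol dehydrates easily. As an alkoxide it is set up for Grob fragmentation, because the equatorial C3–Br bond is antiperiplanar to C1–C2. The secondary bromide can undergo E2, and the bromodiene tolerates neither Pd(0), radicals nor strong acid.
6. The hard points are the congested quaternary stereocentre, the relay of its configuration to C1 and C3, and the geometry of a bromomethylidene whose two flanks (C8–H and C10H2) differ little in size.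
7. The strategy rests on one feature. With C1 at the ketone level, C6 is an enolate carbon that bears a vinyl carbon, so C6–C7 is the bond of an enolate/vinyl halide coupling that closes ring B and sets C6 at once. What is left of ring A (oxygen at C1 and C3, gem-dimethyl at C5) is dimedone 9.

## Retrosynthetic reasoning

**C3–Br, 23 ⇒ 21.**
- The equatorial bromide is traced to the axial, C3-epimeric alcohol of diol 21 through an SN2 displacement with inversion.
- This bond is cut first, so it is made last. Once the bromide is present, any base that touches the C1 hydroxyl would cleave C1–C2 in a Grob sense.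
- The forward reaction must activate the secondary hydroxyl beside the tertiary one under neutral conditions and must outrun E2.

**C9=C12, 21 ⇒ 20.**
- The exocyclic double bond is cut to the C9 carbonyl of enone 20 and a one-carbon bromo ylide.
- The bromodiene is not carried further back because it would not survive the palladium step, the organometallic addition or the hydride.
- The cost is that the geometry depends on the small difference between the planar C8–H flank and the C10 methylene.

**C9 ketal and C3–H, 20 ⇒ 19 ⇒ 18.**
- The enone is kept masked as its ene-ketal until ring A is finished, so the C3 ketone of 18 is the only reducible carbonyl when the hydride is used.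
- No selection between a saturated ketone and an enone is then needed.
- The C3–H bond is cut because the top face of that ketone is closed by the axial C1 hydroxyl and the axial C5 methyl. This should force hydride to the C7 face and give the axial alcohol of 19.

**C1–CH3 and the C3 carbonyl, 18 ⇒ 17 ⇒ 16 ⇒ 15.**
- The group that enters C1 last arrives from the less hindered C7 face, and in 23 that group is the methyl. The methyl is therefore disconnected from the C1 carbonyl of 15, rather than oxygen being added to an alkene.
- Adduct 16 is a vinylogous hemiketal. Brønsted acid would ionise its C1–O bond and collapse it to the transposed enone, erasing C1.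
- The enol ether is therefore opened by a soft iodonium electrophile at C2 under buffered conditions (17), and the iodine is then removed reductively (18).

**C6–C7, 15 ⇒ 12 (key disconnection).**
- Cutting the bond between the enolate carbon and the vinyl carbon opens ring B and removes the only stereocentre of 15.
- Precursor 12 may be racemic, because C6 is planarised on enolisation.
- No other ring-B bond offers this. C6–C11 is an ordinary alkylation that could not be made enantioselective as simply, and cuts at C8–C9 or C9–C10 leave the quaternary centre unsolved.
- The forward reaction needs a chiral palladium catalyst that selects one face of a fully substituted dienolate beside CMe2.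

**C6–C11, 12 ⇒ 10 + 8, and 10 ⇒ 9.**
- Kinetic α′-alkylation of enol ether 10 with the primary iodide of 8 joins the two halves.
- Enol ether 10 is the O-ethyl derivative of 9. Its enol ether differentiates the two carbonyls and later blocks enolisation toward C2.

**Side chain, 8 ⇒ 7 ⇒ 6 ⇒ 5 ⇒ 3 ⇒ 1 + 2 + 4.**
- The primary iodide comes from the chloride 7 by halide exchange.
- The (Z)-iodoalkene comes from iodoalkyne 6 by syn hydrogen transfer, and 6 comes from silylalkyne 5 by direct iododesilylation.
- Ketal 5 comes from ynone 3 and glycol 4, and 3 comes from acylation of 1 with 2.
- All five carbons C7–C11 and the C9 oxygen function are thus bought in two commercial pieces.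

## Alternatives that were turned down

**Alternative 1:**
- *Disconnection.* Both bonds that tie the C10–C11 bridge into ring B (C6–C11 and C9–C10) are removed, which corresponds to an intramolecular [4+2] cycloaddition.
- *Forward key step.* Ring A would come from actinol A2. Its ketone carbon becomes C6 as the inner end of an exocyclic C6=C7 bond conjugated with a bromoallene (C8=C9=C12HBr). An acrylate is attached to the C1 oxygen, and heating should give the tricyclic γ-lactone A1.
- *For.* One step makes ring B, the spiro centre, C7=C8 and the whole bromodiene. The short tether can only deliver C11 to the face of the C1 oxygen, which is the relative configuration of 23, and the absolute configuration is bought with A2. On the C1/C6 relationship, and in principle on the C9=C12 geometry, this plan is stronger than the chosen one.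
- *Against.*
  - The diene terminus C6 is fully substituted and wedged between C5Me2 and the acylated C1 centre.
  - The s-cis conformer pushes C8 against one of these groups, and vinylallenes can escape by [1,5]-hydrogen shift at the temperatures such a cycloaddition would need.
  - The E geometry follows only if the bromoallene is a single axial isomer that survives heating.
  - C1 must first be hydroxylated and a hindered tertiary alcohol acylated.
  - The lactone carbonyl is a carbon that 23 does not contain. Excising it needs a radical decarboxylation at C11 next to a bromodiene, which is itself a radical acceptor.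
- *Comparison.* These corrections cost more steps than the cycloaddition saves. The chosen route offers a precursor (12) reached by one alkylation and a ring closure in which every carbon stays in the product.

**Alternative 2:**
- *Disconnection.* The cut is C5–C6 in ring A, read as the result of a 1,2-shift.
- *Forward key step.* A tertiary cyclopentanol (carbinol carbon C1) carrying the ketal-protected cyclohexenyl ring would meet an electrophilic bromine source and a chiral catalyst. The bromonium ion on C6=C7 pulls C5 from C1 to C6, ring A grows from five to six members, and bromo ketone A3 results.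
- *For.* The quaternary centre is formed by an intramolecular migration that is little affected by crowding, the more substituted carbon migrates, and C1 emerges as the ketone. C3 already stands at the alcohol level, so methyl addition would give a tertiary alcohol that is not a vinylogous hemiketal. Steps 10 and 11 of the chosen route would then be unnecessary, which is a real advantage.
- *Against.*
  - Such expansions draw their driving force from ring strain, and five-to-six expansion releases little, so proton loss or capture of the bromonium ion can compete.
  - The substrate already carries C3. An enantiopure five-membered ring-A building block without a cheap source is needed, and catalyst and substrate control can be mismatched.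
  - Of the two stereocentres created, C7 is thrown away.
  - Its removal requires base on a neopentyl secondary bromide, while A3 is a β-silyloxy ketone prone to E1cB loss of the C3 oxygen.
- *Comparison.* After A3 the same methyl addition, olefination and inversion remain, so the route is longer by the whole synthesis of the carbinol. In the chosen route ring A is bought complete as 9.

**Alternative 3:**
- *Disconnection.* The cut is C8–C9.
- *Forward key step.* The substrate already carries at C6 a (Z)-iodovinyl arm (C7, C8) and a silylalkynyl-ethyl arm (C11, C10, C9, C12). It undergoes oxidative addition at C8 and a 6-exo-dig syn carbopalladation of the alkyne. A hydride donor then replaces palladium on C12 to give dienylsilane A4.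
- *For.* Syn addition places silicon trans to C8, so the exocyclic geometry is fixed by mechanism and would be passed to bromine by halodesilylation. On this point the plan is clearly stronger than step 14 of the chosen route.
- *Against.*
  - The step creates no stereocentre. C6, with a vinyl and an alkyl arm beside CMe2, must already exist as one enantiomer.
  - Making it would need either an intermolecular version of the enolate vinylation used here, or a detour through allylation, cleavage to a neopentyl aldehyde and Z-selective iodo-olefination.
  - A4 must then pass the methyl addition and the electrophilic unmasking of the enol ether, although iodonium reagents also attack vinylsilanes.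
  - Bromodesilylation of a conjugated dienylsilane can run through addition–elimination with loss of geometry, or can start at C7.
- *Comparison.* The plan solves the smaller of the two problems and leaves the larger one open. The chosen strategy does the reverse and accepts a separable isomer problem late in the route.

Key step: step 8

Assumption: the sense of induction of the chiral palladium catalyst cannot be derived for this substrate, so the ligand antipode that gives (6S)-15 is taken, both antipodes being available.

## Route

Step 1
Reactants: 1 bis(trimethylsilyl)acetylene; 2 3-chloropropionyl chloride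
Product: 3 5-chloro-1-(trimethylsilyl)pent-1-yn-3-one
Conditions: AlCl3 (1.1 equiv), CH2Cl2, 0 °C
Reagents that add atoms: none
Why: Friedel–Crafts-type acylative desilylation of a silylalkyne: the acylium ion attacks ipso to silicon through a β-silyl cation, the silyl group leaves as chloride, and the electron-poor ynone does not react a second time.

Step 2
Reactants: 3 5-chloro-1-(trimethylsilyl)pent-1-yn-3-one; 4 ethylene glycol
Product: 5 2-(2-chloroethyl)-2-[(trimethylsilyl)ethynyl]-1,3-dioxolane
Conditions: p-TsOH (cat.), benzene, reflux, Dean–Stark
Reagents that add atoms: none
Why: Acid-catalysed ketalisation with azeotropic removal of water; the silyl cap disfavours conjugate addition of the glycol to the ynone, and the ketal removes the α-acidity that would let the β-chloride eliminate.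

Step 3
Reactants: 5 2-(2-chloroethyl)-2-[(trimethylsilyl)ethynyl]-1,3-dioxolane
Product: 6 2-(2-chloroethyl)-2-(iodoethynyl)-1,3-dioxolane
Conditions: NIS (1.2 equiv), AgNO3 (10 mol %), DMF, rt, dark
Reagents that add atoms: N-iodosuccinimide, O=C1CCC(=O)N1I
Why: Silver-catalysed iododesilylation of a trimethylsilylalkyne gives the 1-iodoalkyne directly and saves a separate protodesilylation; ketal and alkyl chloride are inert under these neutral conditions.

Step 4
Reactants: 6 2-(2-chloroethyl)-2-(iodoethynyl)-1,3-dioxolane
Product: 7 2-(2-chloroethyl)-2-[(Z)-2-iodoethenyl]-1,3-dioxolane
Conditions: 2-nitrobenzenesulfonylhydrazide, Et3N, THF/i-PrOH, rt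
Reagents that add atoms: none
Why: Diimide reduction: concerted syn transfer of two hydrogens to the iodoalkyne gives only the (Z)-iodoalkene and leaves C–I, C–Cl and the ketal untouched; the amine-buffered diimide source avoids acid.

Step 5
Reactants: 7 2-(2-chloroethyl)-2-[(Z)-2-iodoethenyl]-1,3-dioxolane
Product: 8 2-(2-iodoethyl)-2-[(Z)-2-iodoethenyl]-1,3-dioxolane
Conditions: NaI (5 equiv), acetone, reflux
Reagents that add atoms: sodium iodide, [Na+].[I-]
Why: Finkelstein exchange driven by precipitation of the chloride salt; SN2 is possible only at the primary sp3 carbon, so the vinyl iodide keeps its geometry.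

Step 6
Reactants: 9 dimedone
Product: 10 3-ethoxy-5,5-dimethylcyclohex-2-en-1-one
Conditions: EtOH, p-TsOH (cat.), toluene, reflux, Dean–Stark
Reagents that add atoms: ethanol, CCO
Why: Acid-catalysed O-alkylation of the symmetrical 1,3-dione (vinylogous esterification); the enol ether differentiates the two carbonyls and later blocks enolisation toward C2.

Step 7
Reactants: 10 3-ethoxy-5,5-dimethylcyclohex-2-en-1-one; 8 2-(2-iodoethyl)-2-[(Z)-2-iodoethenyl]-1,3-dioxolane
Product: 12 rac-3-ethoxy-6-{2-[2-((Z)-2-iodoethenyl)-1,3-dioxolan-2-yl]ethyl}-5,5-dimethylcyclohex-2-en-1-one, via lithium cross-conjugated dienolate 11 (not isolated)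
Conditions: LDA (commercial, 0.98 equiv relative to 10), THF, −78 °C; then 8, DMPU, −78 °C → rt
Reagents that add atoms: none
Why: Kinetic deprotonation of a 3-alkoxyenone takes place at the α′ carbon C6 (Stork–Danheiser alkylation) and dienolate 11 is alkylated by the primary iodide, DMPU offsetting the hindrance by C5. The slight deficit of amide ensures that no free strong base meets the base-sensitive (Z)-iodide. The new C6 centre is racemic, which does not matter because it is planarised in step 8.

Step 8
Reactants: 12 rac-3-ethoxy-6-{2-[2-((Z)-2-iodoethenyl)-1,3-dioxolan-2-yl]ethyl}-5,5-dimethylcyclohex-2-en-1-one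
Product: 15 (6S)-3-ethoxy-5,5-dimethylspiro[5.5]undeca-2,7-diene-1,9-dione 9-ethylene ketal, via vinylpalladium(II) iodide 13 (not isolated), via C-bound palladacycle 14 (not isolated)
Conditions: Pd2(dba)3 (5 mol %), (R)-DIFLUORPHOS (12 mol %, antipode per the assumption), KOPh (commercial, 2 equiv), THF/toluene, 65–80 °C
Reagents that add atoms: none
Why: Pd(0) inserts with retention into the (Z)-C7–I bond to give 13; phenoxide reversibly removes C6–H, the planar cross-conjugated dienolate replaces iodide on palladium, and the C-bound palladacycle 14 collapses by C–C reductive elimination. The closest known reaction types are the intramolecular palladium-catalysed α-alkenylation of ketone enolates with tethered vinyl halides and the intermolecular asymmetric α-vinylation and α-arylation of α-branched cyclic ketones that build quaternary centres; combining them in a spiro closure beside CMe2 extends both. Ring B (six-membered) closes by reductive elimination from the seven-membered palladacycle, and the Z geometry of the iodide becomes the endocyclic cis C7=C8 bond. C6 is the only new stereocentre: enolisation erases the racemic centre of 12, both enantiomers converge on one achiral enolate, and the chiral bisphosphine decides which enolate face binds and couples. Regioselectivity is secured by the substrate, since the enol ether blocks enolisation toward C2 and coupling through oxygen, C2 or C4 would each need an eight-membered ring. Chemoselectivity is needed against anti elimination of HI from the Z-iodide (H on C8 trans to I), which is why a weak phenoxide base replaces alkoxide or amide bases.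

Step 9
Reactants: 15 (6S)-3-ethoxy-5,5-dimethylspiro[5.5]undeca-2,7-diene-1,9-dione 9-ethylene ketal
Product: 16 (1S,6S)-3-ethoxy-1-hydroxy-1,5,5-trimethylspiro[5.5]undeca-2,7-dien-9-one ethylene ketal
Conditions: MeLi (3 equiv), anhydrous CeCl3 (3.3 equiv), THF, −78 → −40 °C; quench sat. aq NaHCO3 (pH ≥ 8); used crude
Reagents that add atoms: methyllithium, [Li]C
Why: Organocerium 1,2-addition: the oxophilic, weakly basic reagent adds to hindered vinylogous ester carbonyls without deprotonating C4. In the half-chair with C7 pseudoaxial the opposite face of C1 is closed by the pseudoaxial C5 methyl, and the alternative half-chair would force the reagent past the C11 methylene, so methyl should enter past the flat C7–H arm and leave the hydroxyl syn to C11 (1S). The basic quench is needed because 16 is a vinylogous hemiketal.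

Step 10
Reactants: 16 (1S,6S)-3-ethoxy-1-hydroxy-1,5,5-trimethylspiro[5.5]undeca-2,7-dien-9-one ethylene ketal
Product: 17 (1R,6S)-1-hydroxy-2-iodo-1,5,5-trimethylspiro[5.5]undec-7-ene-3,9-dione 9-ethylene ketal (C2 epimers; the 1R label reflects only the higher CIP rank of the iodinated C2)
Conditions: NIS (1.05 equiv), NaHCO3, THF/H2O 4:1, 0 °C, dark; used crude
Reagents that add atoms: N-iodosuccinimide, O=C1CCC(=O)N1I; water, O
Why: Brønsted acid would ionise the doubly activated C1–O bond and give the transposed enone (the Stork–Danheiser outcome), erasing C1. Here the soft iodonium electrophile attacks only the enol ether carbon C2 (iodohydroxylation of an enol ether), water adds to the C3 oxocarbenium ion and the ethoxy group leaves, all near pH 8. The enol ether is far more nucleophilic than C7=C8, the ketal survives, and the C2 configuration is irrelevant.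

Step 11
Reactants: 17 (1R,6S)-1-hydroxy-2-iodo-1,5,5-trimethylspiro[5.5]undec-7-ene-3,9-dione 9-ethylene ketal
Product: 18 (1S,6S)-1-hydroxy-1,5,5-trimethylspiro[5.5]undec-7-ene-3,9-dione 9-ethylene ketal
Conditions: SmI2 (commercial 0.1 M, 2.2 equiv), THF/MeOH, −78 °C
Reagents that add atoms: none
Why: Samarium diiodide reduction of an α-halo ketone: two electron transfers expel iodide, and methanol protonates the samarium enolate at −78 °C faster than it can lose the β-hydroxyl or undergo retro-aldol cleavage. Any 1,2-epoxy ketone formed from 17 would be reduced to the same product.

Step 12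
Reactants: 18 (1S,6S)-1-hydroxy-1,5,5-trimethylspiro[5.5]undec-7-ene-3,9-dione 9-ethylene ketal
Product: 19 (1S,3S,6S)-1,3-dihydroxy-1,5,5-trimethylspiro[5.5]undec-7-en-9-one ethylene ketal
Conditions: L-Selectride (2.5 equiv), THF, −78 °C; then aq NaOH, H2O2, 0 °C
Reagents that add atoms: none
Why: A bulky trialkylborohydride attacks cyclohexanones from the equatorial direction. In the favoured chair of 18 (C1–OH axial, which avoids a syn-axial methyl/methyl pair) the top face of C3 is also closed by the axial C1–OH and C5–CH3, so hydride should arrive from the C7 face and give the axial 3S alcohol cis to the C1 hydroxyl. With C9 still ketalised there is no competing enone, and the low temperature suppresses retro-aldol cleavage.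

Step 13
Reactants: 19 (1S,3S,6S)-1,3-dihydroxy-1,5,5-trimethylspiro[5.5]undec-7-en-9-one ethylene ketal
Product: 20 (1S,3S,6S)-1,3-dihydroxy-1,5,5-trimethylspiro[5.5]undec-7-en-9-one
Conditions: 1 M aq HCl (cat.), THF/H2O, 0 °C → rt
Reagents that add atoms: water, O
Why: The allylic ketal ionises readily, so dilute acid suffices; the C1 alcohol is no longer allylic and survives, and C7=C8 cannot leave conjugation because C6 bears no hydrogen. Acetone is avoided so that the cis-1,3-diol is not tied up as an acetonide.

Step 14
Reactants: 20 (1S,3S,6S)-1,3-dihydroxy-1,5,5-trimethylspiro[5.5]undec-7-en-9-one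
Product: 21 (1S,3S,6S,9E)-9-(bromomethylidene)-1,5,5-trimethylspiro[5.5]undec-7-ene-1,3-diol
Conditions: [Ph3PCH2Br]Br (4 equiv), KOt-Bu (3.9 equiv), THF, −78 °C; then 20, −78 → 0 °C
Reagents that add atoms: (bromomethyl)triphenylphosphonium bromide, BrC[P+](c1ccccc1)(c1ccccc1)c1ccccc1.[Br-]
Why: Wittig bromomethylenation with a lithium-free ylide; the excess covers the two hydroxyl groups, which carry no leaving group or ring-A carbonyl that base could exploit. In the kinetically controlled puckered transition state the smaller carbonyl flank (planar C8–H) should sit near the P-phenyl groups and the ylide bromine should end cis to the bulkier C10 methylene, which predicts the E isomer as the major one. The minor geometric isomer is removed by chromatography.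

Step 15
Reactants: 21 (1S,3S,6S,9E)-9-(bromomethylidene)-1,5,5-trimethylspiro[5.5]undec-7-ene-1,3-diol
Product: 23 (1S,3R,6S,9E)-3-bromo-9-(bromomethylidene)-1,5,5-trimethylspiro[5.5]undec-7-en-1-ol, via C3 oxyphosphonium bromide 22 (not isolated)
Conditions: CBr4 (1.5 equiv), PPh3 (1.6 equiv), 2,6-lutidine (0.3 equiv), CH2Cl2, 0 °C → rt
Reagents that add atoms: carbon tetrabromide, BrC(Br)(Br)Br
Why: Appel reaction: only the secondary C3 hydroxyl should form oxyphosphonium ion 22, because the C1 hydroxyl is tertiary and flanked by C6. Bromide displaces the phosphine oxide from the C7 face with inversion, turning the axial 3S alcohol into the equatorial 3R bromide. The step is last and neutral because any later base would trigger Grob fragmentation of the γ-bromo alkoxide.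

## Compound list

1 | bis(trimethylsilyl)acetylene | C[Si](C)(C)C#C[Si](C)(C)C | starting material
2 | 3-chloropropionyl chloride | ClCCC(=O)Cl | starting material
3 | 5-chloro-1-(trimethylsilyl)pent-1-yn-3-one | ClCCC(=O)C#C[Si](C)(C)C | intermediate
4 | ethylene glycol | OCCO | starting material
5 | 2-(2-chloroethyl)-2-[(trimethylsilyl)ethynyl]-1,3-dioxolane | ClCCC1(OCCO1)C#C[Si](C)(C)C | intermediate
6 | 2-(2-chloroethyl)-2-(iodoethynyl)-1,3-dioxolane | ClCCC1(OCCO1)C#CI | intermediate
7 | 2-(2-chloroethyl)-2-[(Z)-2-iodoethenyl]-1,3-dioxolane | ClCCC1(OCCO1)/C=C\I | intermediate
8 | 2-(2-iodoethyl)-2-[(Z)-2-iodoethenyl]-1,3-dioxolane | ICCC1(OCCO1)/C=C\I | intermediate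
9 | dimedone | CC1(C)CC(=O)CC(=O)C1 | starting material
10 | 3-ethoxy-5,5-dimethylcyclohex-2-en-1-one | CCOC1=CC(=O)CC(C)(C)C1 | intermediate
11 | lithium cross-conjugated dienolate of 10 (not isolated) | CCOC1=CC([O-])=CC(C)(C)C1.[Li+] | intermediate
12 | rac-3-ethoxy-6-{2-[2-((Z)-2-iodoethenyl)-1,3-dioxolan-2-yl]ethyl}-5,5-dimethylcyclohex-2-en-1-one | CC1(C)CC(OCC)=CC(=O)C1CCC2(OCCO2)/C=C\I | intermediate
13 | vinylpalladium(II) iodide from 12, ligand omitted (not isolated) | CC1(C)CC(OCC)=CC(=O)C1CCC2(OCCO2)/C=C\[Pd]I | intermediate
14 | seven-membered C-bound palladacycle, ligand omitted (not isolated) | CC1(C)CC(OCC)=CC(=O)[C@]12CCC3(OCCO3)C=C[Pd]2 | intermediate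
15 | (6S)-3-ethoxy-5,5-dimethylspiro[5.5]undeca-2,7-diene-1,9-dione 9-ethylene ketal | CC1(C)CC(OCC)=CC(=O)[C@@]12C=CC3(CC2)OCCO3 | intermediate
16 | (1S,6S)-3-ethoxy-1-hydroxy-1,5,5-trimethylspiro[5.5]undeca-2,7-dien-9-one ethylene ketal | CC1(C)CC(OCC)=C[C@](C)(O)[C@@]12C=CC3(CC2)OCCO3 | intermediate
17 | (1R,6S)-1-hydroxy-2-iodo-1,5,5-trimethylspiro[5.5]undec-7-ene-3,9-dione 9-ethylene ketal, C2 epimers | CC1(C)CC(=O)C(I)[C@](C)(O)[C@@]12C=CC3(CC2)OCCO3 | intermediate
18 | (1S,6S)-1-hydroxy-1,5,5-trimethylspiro[5.5]undec-7-ene-3,9-dione 9-ethylene ketal | CC1(C)CC(=O)C[C@](C)(O)[C@@]12C=CC3(CC2)OCCO3 | intermediate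
19 | (1S,3S,6S)-1,3-dihydroxy-1,5,5-trimethylspiro[5.5]undec-7-en-9-one ethylene ketal | CC1(C)C[C@H](O)C[C@](C)(O)[C@@]12C=CC3(CC2)OCCO3 | intermediate
20 | (1S,3S,6S)-1,3-dihydroxy-1,5,5-trimethylspiro[5.5]undec-7-en-9-one | CC1(C)C[C@H](O)C[C@](C)(O)[C@@]12C=CC(=O)CC2 | intermediate
21 | (1S,3S,6S,9E)-9-(bromomethylidene)-1,5,5-trimethylspiro[5.5]undec-7-ene-1,3-diol | CC1(C)C[C@H](O)C[C@](C)(O)[C@@]12C=C/C(=C/Br)CC2 | intermediate
22 | C3 oxyphosphonium bromide of 21 (not isolated) | CC1(C)C[C@H](O[P+](c3ccccc3)(c3ccccc3)c3ccccc3)C[C@](C)(O)[C@@]12C=C/C(=C/Br)CC2.[Br-] | intermediate
23 | (1S,3R,6S,9E)-3-bromo-9-(bromomethylidene)-1,5,5-trimethylspiro[5.5]undec-7-en-1-ol | CC1(C)C[C@@H](Br)C[C@](C)(O)[C@@]12C=C/C(=C/Br)CC2 | target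

## Step count and least certain steps

Total: 15 steps. Longest linear sequence: 14 steps (steps 1–5 and 7–15). Step 6 is the one-step branch from 9.

**Step 8 (key step).**
- *What may go wrong.* Enolate binding and reductive elimination may be slow at the fully substituted C6 beside CMe2. Dehydroiodination of the Z-iodide, protodepalladation or C–O coupling with phenoxide could then take over. Face discrimination may also be insufficient, because the two flanks of the enolate lie far from the ligand.
- *Fallback (sets out from 10, returns at 15).* Ring B is closed without palladium and C6 is made stereogenic afterwards. Commercial 1,5-dichloropentan-3-one is ketalised with 4 to 2,2-bis(2-chloroethyl)-1,3-dioxolane F1 and converted with NaI into 2,2-bis(2-iodoethyl)-1,3-dioxolane F2. Two successive LDA deprotonations of 10 in the presence of F2 give, by intermolecular and then intramolecular C6 alkylation, the achiral saturated spiro ketal F3. Mild aqueous acid frees the C9 ketone, giving 3-ethoxy-5,5-dimethylspiro[5.5]undec-2-ene-1,9-dione F4, in which C8 and C10 are enantiotopic. A chiral lithium amide with Me3SiCl present (enantioselective deprotonation) gives the C8=C9 silyl enol ether F5. Saegusa–Ito oxidation gives the spiro enone F6, and TMSOTf-catalysed ketalisation with 1,2-bis(trimethylsilyloxy)ethane returns 15.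

**Step 9.**
- *What may go wrong.* Facial selectivity may be poor because the two half-chairs differ only by an axial sp2 versus an axial sp3 arm. Addition to the hindered carbonyl may be incomplete, and the C1–O bond may ionise during work-up.
- *Fallback (sets out from 16 in any epimer ratio, returns at 19).* C1 is derived from C3 instead of from the facial bias at C1. Brief contact with PPTS in wet CH2Cl2 lets 16 collapse to (6S)-1,5,5-trimethylspiro[5.5]undeca-1,7-diene-3,9-dione 9-ethylene ketal F7. Corey–Bakshi–Shibata reduction, with the oxazaborolidine antipode that delivers the 3S configuration, gives the allylic alcohol F8. Vanadium-catalysed hydroxyl-directed epoxidation with t-BuOOH gives the 1,2-epoxide syn to the C3 hydroxyl, epoxy alcohol F9. LiAlH4 opens it at C2, the only accessible carbon, in trans-diaxial fashion; the C1–O bond stays, and 19 results.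

**Step 14.**
- *What may go wrong.* E/Z control may be poor because C8–H and C10H2 differ little. The basic ylide may enolise the enone, and the ylide may scramble its halogen.
- *Fallback (sets out from 20, returns at 23).* The geometry is set by site-selective oxidative addition instead of by the olefination. Excess PPh3/CBr4 converts the C9 carbonyl into a dibromomethylidene group (Ramirez olefination) and carries out the C3 Appel inversion in the same operation, giving (1S,3R,6S)-3-bromo-9-(dibromomethylidene)-1,5,5-trimethylspiro[5.5]undec-7-en-1-ol F10. Pd(PPh3)4/Bu3SnH then replaces the vinylic bromine cis to the flat C8–H flank, where the square-planar palladium fragment meets no out-of-plane hydrogen. This leaves the bromine cis to C10 and gives 23. No basic step follows the introduction of the C3 bromide.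

**Step 15.**
- *What may go wrong.* E2 elimination from the axial oxyphosphonium ion (antiperiplanar axial hydrogens at C2 and C4), engagement of the tertiary hydroxyl in a cyclic phosphorane, or acid-induced dehydration at C1.
- *Fallback (sets out from 21, returns at 23).* Both oxygens are tied into one leaving group. SOCl2/Et3N converts the cis-1,3-diol into the bridged cyclic sulfite F11, which protects C1 while it activates C3. LiBr in DMF opens it by SN2 at the secondary carbon from the C7 face, and aqueous work-up hydrolyses the remaining C1 sulfite half-ester to give 23.

## Further compounds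

F1 | step 8 | 2,2-bis(2-chloroethyl)-1,3-dioxolane | ClCCC1(CCCl)OCCO1
F2 | step 8 | 2,2-bis(2-iodoethyl)-1,3-dioxolane | ICCC1(CCI)OCCO1
F3 | step 8 | 3-ethoxy-5,5-dimethylspiro[5.5]undec-2-ene-1,9-dione 9-ethylene ketal (achiral) | CC1(C)CC(OCC)=CC(=O)C12CCC3(CC2)OCCO3
F4 | step 8 | 3-ethoxy-5,5-dimethylspiro[5.5]undec-2-ene-1,9-dione (achiral) | CC1(C)CC(OCC)=CC(=O)C12CCC(=O)CC2
F5 | step 8 | (6S)-3-ethoxy-5,5-dimethyl-9-(trimethylsilyloxy)spiro[5.5]undeca-2,8-dien-1-one | CC1(C)CC(OCC)=CC(=O)[C@@]12CC=C(O[Si](C)(C)C)CC2
F6 | step 8 | (6S)-3-ethoxy-5,5-dimethylspiro[5.5]undeca-2,7-diene-1,9-dione | CC1(C)CC(OCC)=CC(=O)[C@@]12C=CC(=O)CC2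
F7 | step 9 | (6S)-1,5,5-trimethylspiro[5.5]undeca-1,7-diene-3,9-dione 9-ethylene ketal | CC1(C)CC(=O)C=C(C)[C@@]12C=CC3(CC2)OCCO3
F8 | step 9 | (3S,6S)-3-hydroxy-1,5,5-trimethylspiro[5.5]undeca-1,7-dien-9-one ethylene ketal | CC1(C)C[C@H](O)C=C(C)[C@@]12C=CC3(CC2)OCCO3
F9 | step 9 | 1,2-epoxide of F8, oxygen syn to the C3 hydroxyl | CC1(C)C[C@H](O)[C@@H]4O[C@]4(C)[C@@]12C=CC3(CC2)OCCO3
F10 | step 14 | (1S,3R,6S)-3-bromo-9-(dibromomethylidene)-1,5,5-trimethylspiro[5.5]undec-7-en-1-ol | CC1(C)C[C@@H](Br)C[C@](C)(O)[C@@]12C=CC(=C(Br)Br)CC2
F11 | step 15 | bridged cyclic sulfite of diol 21 (configuration at sulfur open) | CC1(C)C[C@H]4C[C@](C)(OS(=O)O4)[C@@]12C=C/C(=C/Br)CC2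
A1 | alternative 1 | tricyclic γ-lactone with the complete (E)-bromodiene and a C3 silyl ether | CC1(C)C[C@H](O[Si](C)(C)C(C)(C)C)C[C@]2(C)OC(=O)[C@H]3C/C(=C\Br)C=C[C@@]123
A2 | alternative 1 | actinol, (4R,6R)-4-hydroxy-2,2,6-trimethylcyclohexanone | O=C1C(C)(C)C[C@H](O)C[C@H]1C
A3 | alternative 2 | 7-bromo spiro[5.5] C1 ketone with C9 ketal and C3 silyl ether | CC1(C)C[C@H](O[Si](C)(C)C(C)(C)C)CC(=O)[C@@]12[C@H](Br)CC3(CC2)OCCO3
A4 | alternative 3 | spiro dienylsilane, silicon trans to C8 | CC1(C)CC(OCC)=CC(=O)[C@@]12C=C/C(=C/[Si](C)(C)C)CC2
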